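The route rests on reading the isopropyl carbinol C4 of the cyclopentane as a ketone. The quaternary fusion carbon C1 is then its β-carbon, the fusion CH C5 its α-carbon, and C5–C6(O) an anti aldol pair. One operation forms C1–C10 and C5–C6 and sets C1, C5 and C6 without closing a ring: enantioselective copper-catalysed 1,4-addition of a 1-silylvinylalane to 3-methylcyclopentenone, then aldol capture of the C4–C5 enolate with 3-iodobut-3-enal. The precursors are three small achiral pieces. The product holds twelve of the fifteen skeletal carbons and both handles, masked vinyl (C10, C9) and iodoalkene (C8), for a later C8–C9 closure of the cycloheptane.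

Key step: step 4

**Remarks on the chemistry**
- **Numbering:** C1 is the quaternary fusion carbon (bears CH3). C2 and C3 are the cyclopentane CH2 groups. C4 is the isopropyl carbinol, C5 the fusion CH, C6 the acyloxy CH, and C7 a CH2. C8 is the methyl carbinol, C9 the secondary carbinol, and C10 the CH2 joined to C1. β is the face of the C1 methyl group.
- **Target stereochemistry:** the target SMILES reads 1β-CH3, 5α-H (trans fusion), 4β-OH/4α-iPr, 6α-OAr, 8β-OH/8α-CH3 and 9α-OH, so the 8,9-diol is trans. In azulene numbering this is (3R,3aS,4S,6S,7S,8aR).
- **Match of aldol 8 to the target:** the descriptors of 8, (S)-C1, (S)-C5 and (S)-C6, map onto 8aR, 3aS and 4S of the target.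
- **Where stereocentres are set:** C1, C5 and C6 in step 4; C4 in step 7; C9 in step 10; C8 in step 12.
- **Assumption:** both enantiomers of the NHC ligand are available and the one giving (S)-C1 in 8 is used. The sense of induction is to be confirmed on the simple conjugate adduct.
- **Design choices:**
  - (i) The alane is kept near one equivalent and the aldehyde is used as a fresh, dried solution. Left-over C–Al bonds and traces of acid or base are what would consume or isomerise it.
  - (ii) Silicon is removed while C4 is still a ketone, since the acid needed would ionise the tertiary C4 carbinol.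
  - (iii) O6 carries a benzyl ether, which survives that acid and is orthogonal to the O9 silyl ether.

Step 1
Reactants: 1 3-butyn-1-ol
Product: 2 3-iodobut-3-en-1-ol
Conditions: NaI, TMSCl, H2O (0.5 equiv per TMSCl), MeCN, 0 °C → rt
Reagents that add atoms: sodium iodide, [Na+].[I-]
Why: Markovnikov hydroiodination of a terminal alkyne by HI generated in situ puts iodine on the internal carbon (future C8), and any silyl ether formed on the alcohol falls off in the aqueous work-up.

Step 2
Reactants: 2 3-iodobut-3-en-1-ol
Product: 3 3-iodobut-3-enal
Conditions: Dess–Martin periodinane, CH2Cl2, 0 °C → rt; short silica plug, solution dried over 4 Å MS and used the same day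
Reagents that add atoms: none
Why: Dess–Martin oxidation is non-aqueous and free of amine base, so the primary alcohol should stop at the aldehyde and the β,γ-double bond should not move into conjugation.

Step 3
Reactants: 4 trimethylsilylacetylene
Product: 5 diisobutyl[1-(trimethylsilyl)vinyl]aluminium
Conditions: iBu2AlH (1.0 equiv), hexanes/THF 5:1, 55 °C; solution used directly in step 4
Reagents that add atoms: diisobutylaluminium hydride, CC(C)C[AlH]CC(C)C
Why: Hydroalumination (syn Al–H addition) of a silylacetylene places aluminium on the silicon-bearing carbon, where the C–Al bond is stabilised by silicon, and the THF co-solvent tempers the hydride so that deprotonation to the alkynylalane stays minor.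

Step 4
Reactants: 6 3-methylcyclopent-2-enone; 5 diisobutyl[1-(trimethylsilyl)vinyl]aluminium; 3 3-iodobut-3-enal
Product: 8 (2S,3S)-2-[(1S)-1-hydroxy-3-iodobut-3-enyl]-3-methyl-3-[1-(trimethylsilyl)vinyl]cyclopentanone (anti aldol; C1 methyl β; H5 α; O6 α), via aluminium enolate 7 (not isolated)
Conditions: Cu(OTf)2 (5 mol %), chiral sulfonate-bearing bidentate NHC–Ag(I) complex (2.5 mol % dimer), 5 (1.3 equiv), THF, −15 °C; then 3 (2 equiv) in THF, −78 → −40 °C; aq. Rochelle salt, −40 °C → rt
Reagents that add atoms: none
Why: Alkenyl transfer from 5 to the NHC–Cu centre, 1,4-addition to the aluminium-activated enone and reductive elimination form C1–C10 and release the diisobutylaluminium enolate 7 with its double bond fixed between C4 and C5 (a regioisomer that deprotonation of the saturated ketone would not give); 7 binds aldehyde 3 at its Lewis-acidic aluminium and forms C5–C6 through a closed six-membered Zimmerman–Traxler array. The closest known reaction types are the NHC–Cu-catalysed enantioselective conjugate addition of silicon-substituted vinylaluminium reagents to β-substituted cyclopentenones and the tandem conjugate addition–aldol reaction of aluminium or zinc enolates; the aldol half is less tested on an enolate flanked by a quaternary carbon, which is where the route carries its risk. No ring is closed. C1 is controlled by the catalyst (ligand enantiomer chosen for (S)-C1, methyl β), C5 by approach of the aldehyde to the ring face opposite the bulky 1-silylvinyl group (C6 trans to C10, H5 α), and C6 by the ring-locked E geometry of the enolate, which with the aldehyde side chain equatorial in the chair gives the anti aldol (O6 α). The step needs 1,4- over 1,2-addition, alkenyl over isobutyl transfer, and C–C bond formation faster than proton transfer from the acidic C7 methylene of 3, hydride or alkenyl transfer from aluminium, retro-aldol equilibration and Tishchenko-type over-reaction. These are secured by copper catalysis, by the faster transmetalation of the sp2 C–Al bond, by the low basicity and high oxophilicity of aluminium, by keeping 5 close to stoichiometric, and by adding 3 cold and quenching cold.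

Step 5
Reactants: 8 anti-aldol ketone
Product: 9 O6-benzyl ether of 8
Conditions: BnOC(=NH)CCl3 (2 equiv), TfOH (10 mol %), CH2Cl2/cyclohexane 1:2, 0 °C → rt
Reagents that add atoms: benzyl 2,2,2-trichloroacetimidate, N=C(OCc1ccccc1)C(Cl)(Cl)Cl
Why: Acid-catalysed O-alkylation with the trichloroacetimidate needs no base, so the β-hydroxy ketone can neither cleave by retro-aldol reaction nor eliminate, and the benzyl ether withstands the acid, organometal, borane, chromium, peracid and hydride steps ahead while staying orthogonal to the later O9 silyl ether.

Step 6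
Reactants: 9 O6-benzyl ether of 8
Product: 10 O6-benzyl vinyl ketone (C1 now bears CH=CH2; C1, C5, C6 unchanged)
Conditions: CF3CO2H (5 equiv), CHCl3, 0 °C → rt
Reagents that add atoms: none
Why: Electrophilic protodesilylation: ipso protonation of the vinylsilane gives a β-silyl-stabilised cation that loses Me3Si to trifluoroacetate, a conversion known for 3-alkyl-3-(1-silylvinyl)cyclopentanones, and it is placed here because the molecule still holds no acid-labile tertiary carbinol or silyl ether, while the weak acid and short contact time should leave the enolisable C5 centre alone.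

Step 7
Reactants: 10 O6-benzyl vinyl ketone
Product: 11 C4 tertiary alcohol (4β-OH; 4α-isopropyl)
Conditions: anhydrous CeCl3 (3.5 equiv), iPrMgCl (3 equiv), THF, −78 °C; then 10, −78 → −40 °C; aq. NH4Cl
Reagents that add atoms: isopropylmagnesium chloride, CC(C)[Mg]Cl
Why: Organocerium 1,2-addition: the oxophilic, weakly basic reagent should add to the hindered, enolisable β-alkoxy ketone instead of deprotonating it, reducing it or exchanging the alkenyl iodide at −78 °C, and it reaches C4 from the α face, opposite the C5 side chain and the C1 methyl group, so that isopropyl ends α and O4 β.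

Step 8
Reactants: 11 C4 tertiary alcohol
Product: 13 C9 primary alcohol (C1–CH2–CH2OH), via B-alkyl-9-BBN adduct 12 (not isolated)
Conditions: 9-BBN (3 equiv), THF, 0 °C → rt; then 3 M NaOH, 30% H2O2, 0 °C
Reagents that add atoms: 9-borabicyclo[3.3.1]nonane, B1C2CCCC1CCC2 (kept only in 12); hydrogen peroxide, OO
Why: Hydroboration–oxidation: 9-BBN puts boron on the terminal carbon C9 of the monosubstituted vinyl group while the iodine-deactivated alkene reacts far more slowly (the selectivity on which B-alkyl Suzuki cyclisations of halodienes rely), the excess reagent covers the tertiary OH, and C–B oxidation gives the primary alcohol.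

Step 9
Reactants: 13 C9 primary alcohol
Product: 14 C9 aldehyde (C1–CH2–CHO)
Conditions: Dess–Martin periodinane, CH2Cl2, 0 °C → rt
Reagents that add atoms: none
Why: Dess–Martin oxidation stops at the aldehyde, leaves the tertiary alcohol and the alkenyl iodide untouched, and no lactol can form because O4 (β) and the C10–C9 chain (α) lie on opposite faces of the cyclopentane.

Step 10
Reactants: 14 C9 aldehyde
Product: 15 trans-fused hydroazulene allylic alcohol (9α-OH; 8-methylene; 6α-OBn; 4β-OH)
Conditions: CrCl2 (8 equiv), NiCl2 (0.08 equiv), degassed DMSO, 0.005 M, rt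
Reagents that add atoms: none
Why: Nozaki–Hiyama–Kishi reaction: nickel inserts into the C8–I bond, chromium(III) takes over the alkenyl group and adds it only to the aldehyde (free tertiary OH tolerated), closing the cycloheptane at C8–C9 in a 7-exo-trig mode under high dilution, and C9 should be set with O9 α because the chromium-bound oxygen takes the pseudo-equatorial position, whereas the β orientation would be syn-diaxial to the C1 methyl group.

Step 11
Reactants: 15 allylic alcohol
Product: 16 9α-tert-butyldimethylsilyl ether of 15
Conditions: TBSOTf (1.2 equiv), 2,6-lutidine (2 equiv), CH2Cl2, −78 °C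
Reagents that add atoms: tert-butyldimethylsilyl triflate, CC(C)(C)[Si](C)(C)OS(=O)(=O)C(F)(F)F
Why: Silyl triflate silylation at −78 °C distinguishes the secondary allylic alcohol from the buried tertiary C4 hydroxyl, removes the hydrogen-bond donor that would steer a peracid to the α face, and adds bulk to that face.

Step 12
Reactants: 16 9α-silyl ether
Product: 17 C8 spiro-epoxide (epoxide O β; epoxide CH2 α)
Conditions: mCPBA (1.5 equiv), CH2Cl2, −20 → 0 °C
Reagents that add atoms: 3-chloroperoxybenzoic acid, OOC(=O)c1cccc(Cl)c1
Why: Prilezhaev epoxidation under steric control: with no free allylic OH to guide it, the peracid should reach the only alkene from the β face, because the α face is screened by the neighbouring 9α-silyloxy group and the 1,3-related 6α-benzyloxy group, which sets C8 with its oxygen β.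

Step 13
Reactants: 17 C8 spiro-epoxide
Product: 18 C8 tertiary alcohol (8β-OH; 8α-CH3; 9α-OTBS; 6α-OBn)
Conditions: LiEt3BH (4 equiv), THF, 0 °C → rt; aq. NH4Cl
Reagents that add atoms: none
Why: SN2 opening of the 1,1-disubstituted epoxide by triethylborohydride occurs at the unhindered CH2, so the C8–O bond and the C8 configuration are kept and the CH2 becomes the α-oriented C8 methyl group.

Step 14
Reactants: 18 C8 tertiary alcohol
Product: 19 4β,6α,8β-triol with 9α-OTBS
Conditions: H2 (1 atm), 20% Pd(OH)2/C, EtOAc, rt
Reagents that add atoms: none
Why: Catalytic hydrogenolysis cleaves the only benzylic C–O bond, no alkene or halide is left to be reduced, and the aprotic solvent keeps the silyl ether in place, which leaves O6 as the only free secondary hydroxyl.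

Step 15
Reactants: 20 4-hydroxybenzoic acid
Product: 22 4-(tert-butyldimethylsilyloxy)benzoic acid, via bis-silyl derivative 21 (not isolated)
Conditions: TBSCl (2.5 equiv), imidazole (5 equiv), DMF, rt; then AcOH/THF/H2O 3:1:1, rt
Reagents that add atoms: tert-butyldimethylsilyl chloride, CC(C)(C)[Si](C)(C)Cl
Why: Exhaustive silylation followed by mild hydrolysis exploits the much greater lability of a silyl ester compared with an aryl silyl ether, giving the phenol-protected acid.

Step 16
Reactants: 19 4β,6α,8β-triol with 9α-OTBS; 22 4-(tert-butyldimethylsilyloxy)benzoic acid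
Product: 24 O6 4-(tert-butyldimethylsilyloxy)benzoate of 19, via mixed anhydride 23 (not isolated)
Conditions: 22 (2 equiv), 2,4,6-Cl3C6H2COCl, Et3N, toluene, rt; then 19, DMAP, toluene, rt → 50 °C
Reagents that add atoms: 2,4,6-trichlorobenzoyl chloride, O=C(Cl)c1c(Cl)cc(Cl)cc1Cl (kept only in 23)
Why: Yamaguchi esterification: the DMAP-activated aroyl group is taken up by the single secondary hydroxyl O6, the tertiary hydroxyls at C4 and C8 being too hindered to acylate, and C6 keeps its configuration since its C–O bond is not touched.

Step 17
Reactants: 24 bis-silylated ester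
Product: 25 CNP0197754.1, (3R,3aS,4S,6S,7S,8aR)-3,6,7-trihydroxy-6,8a-dimethyl-3-(propan-2-yl)decahydroazulen-4-yl 4-hydroxybenzoate
Conditions: HF·pyridine, pyridine, THF, 0 °C → rt
Reagents that add atoms: none
Why: Fluoride-driven Si–O cleavage removes the aryl and the O9 silyl ethers in one operation, the pyridine buffer protecting the acid-sensitive tertiary carbinols and the non-basic medium preventing ester migration or hydrolysis.

**Compound list**
1 | 3-butyn-1-ol | C#CCCO | starting material
2 | 3-iodobut-3-en-1-ol | C=C(I)CCO | intermediate
3 | 3-iodobut-3-enal | C=C(I)CC=O | intermediate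
4 | trimethylsilylacetylene | C#C[Si](C)(C)C | starting material
5 | diisobutyl[1-(trimethylsilyl)vinyl]aluminium | C=C([Si](C)(C)C)[Al](CC(C)C)CC(C)C | intermediate
6 | 3-methylcyclopent-2-enone | CC1=CC(=O)CC1 | starting material
7 | diisobutylaluminium C4–C5 enolate of the conjugate adduct | CC(C)C[Al](CC(C)C)OC1=C[C@@](C)(C(=C)[Si](C)(C)C)CC1 | intermediate
8 | (2S,3S)-2-[(1S)-1-hydroxy-3-iodobut-3-enyl]-3-methyl-3-[1-(trimethylsilyl)vinyl]cyclopentanone | O=C1CC[C@](C)(C(=C)[Si](C)(C)C)[C@H]1[C@@H](O)CC(I)=C | intermediate
9 | O6-benzyl ether of 8 | O=C1CC[C@](C)(C(=C)[Si](C)(C)C)[C@H]1[C@@H](OCc2ccccc2)CC(I)=C | intermediate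
10 | O6-benzyl vinyl ketone | O=C1CC[C@](C)(C=C)[C@H]1[C@@H](OCc2ccccc2)CC(I)=C | intermediate
11 | C4 tertiary alcohol (4β-OH, 4α-iPr) | CC(C)[C@]1(O)CC[C@](C)(C=C)[C@H]1[C@@H](OCc2ccccc2)CC(I)=C | intermediate
12 | B-alkyl-9-BBN adduct (boron on C9) | CC(C)[C@]1(O)CC[C@](C)(CCB2C3CCCC2CCC3)[C@H]1[C@@H](OCc2ccccc2)CC(I)=C | intermediate
13 | C9 primary alcohol | CC(C)[C@]1(O)CC[C@](C)(CCO)[C@H]1[C@@H](OCc2ccccc2)CC(I)=C | intermediate
14 | C9 aldehyde | CC(C)[C@]1(O)CC[C@](C)(CC=O)[C@H]1[C@@H](OCc2ccccc2)CC(I)=C | intermediate
15 | trans-hydroazulene allylic alcohol (9α-OH, 8-methylene) | CC(C)[C@]1(O)CC[C@]2(C)C[C@H](O)C(=C)C[C@H](OCc3ccccc3)[C@H]21 | intermediate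
16 | 9α-TBS ether of 15 | CC(C)[C@]1(O)CC[C@]2(C)C[C@H](O[Si](C)(C)C(C)(C)C)C(=C)C[C@H](OCc3ccccc3)[C@H]21 | intermediate
17 | C8 spiro-epoxide (O β) | CC(C)[C@]1(O)CC[C@]2(C)C[C@H](O[Si](C)(C)C(C)(C)C)[C@]3(CO3)C[C@H](OCc4ccccc4)[C@H]21 | intermediate
18 | 8β-hydroxy-8α-methyl compound | CC(C)[C@]1(O)CC[C@]2(C)C[C@H](O[Si](C)(C)C(C)(C)C)[C@@](C)(O)C[C@H](OCc3ccccc3)[C@H]21 | intermediate
19 | 4β,6α,8β-triol with 9α-OTBS | CC(C)[C@]1(O)CC[C@]2(C)C[C@H](O[Si](C)(C)C(C)(C)C)[C@@](C)(O)C[C@H](O)[C@H]21 | intermediate
20 | 4-hydroxybenzoic acid | O=C(O)c1ccc(O)cc1 | starting material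
21 | tert-butyldimethylsilyl 4-(tert-butyldimethylsilyloxy)benzoate | CC(C)(C)[Si](C)(C)OC(=O)c1ccc(O[Si](C)(C)C(C)(C)C)cc1 | intermediate
22 | 4-(tert-butyldimethylsilyloxy)benzoic acid | CC(C)(C)[Si](C)(C)Oc1ccc(C(=O)O)cc1 | intermediate
23 | mixed anhydride of 22 with 2,4,6-trichlorobenzoic acid | CC(C)(C)[Si](C)(C)Oc1ccc(cc1)C(=O)OC(=O)c2c(Cl)cc(Cl)cc2Cl | intermediate
24 | O6 4-(TBSO)benzoate, 9α-OTBS | CC(C)[C@]1(O)CC[C@]2(C)C[C@H](O[Si](C)(C)C(C)(C)C)[C@@](C)(O)C[C@H](OC(=O)c3ccc(O[Si](C)(C)C(C)(C)C)cc3)[C@H]21 | intermediate
25 | CNP0197754.1 | CC(C)[C@]1(O)CC[C@]2(C)C[C@H](O)[C@@](C)(O)C[C@H](OC(=O)c3ccc(O)cc3)[C@H]21 | target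

Total steps: 17. Longest linear sequence: 15 (steps 1, 2, 4–14, 16, 17).

**Steps most likely to fail**

**Step 4.** The hindered aluminium enolate may be captured too slowly. Proton transfer from the acidic methylene of the aldehyde, hydride or alkenyl transfer from aluminium to the aldehyde, or Tishchenko-type over-reaction could then take over.

The fallback sets out from 6 and 5 and separates the two bond formations. The conjugate addition is run alone and enolate 7 is silylated in the flask with TMSOTf to give the isolable trimethylsilyl enol ether F1. MeLi in THF at 0 °C releases the regiodefined lithium enolate F2. ZnCl2 at −78 °C converts it into the less basic chlorozinc enolate F3. Addition of 3 should then give the anti aldol through the same kind of closed transition state, free of catalyst residues and surplus alane. The route is rejoined at 8.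

**Step 10.** The closure may show poor facial selectivity at the aldehyde carbon, or may prefer the pseudo-axial alkoxide, so that C9 is formed in the wrong sense.

The fallback sets out from 14 and accepts the closure whatever its C9 outcome. The 9β-alcohol F4, alone or together with 15, is oxidised with Dess–Martin periodinane to the α-methylene ketone F5. Corey–Bakshi–Shibata reduction then sets C9 under reagent control by 1,2-delivery of hydride to the β face. The conditions are (R)-Me-CBS, assigned by the usual model with the alkenyl carbon C8 as the large group, with catecholborane in toluene at −78 °C. The route is rejoined at 15.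

**Step 12.** Oxygen transfer to the exocyclic methylene may show poor facial selectivity, because the seven-membered ring is flexible and the 9α-silyloxy group may lie close to the alkene plane.

The fallback sets out from 16 and replaces peracid epoxidation by catalytic osmylation (OsO4, NMO, acetone/H2O). Attack anti to an allylic ether oxygen is an established empirical trend for this reaction, and the bulkier reagent feels the two α-oriented ethers more strongly. This should give the 8β-hydroxy-8α-hydroxymethyl diol F6. Selective sulfonylation of the primary hydroxyl (TsCl, pyridine, 0 °C) gives the primary monotosylate F7. LiEt3BH removes the sulfonate, directly or through epoxide 17 formed in the flask. The route is rejoined at 18.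

Further compounds
F1 | step 4 | trimethylsilyl enol ether of the conjugate adduct | C[Si](C)(C)OC1=C[C@@](C)(C(=C)[Si](C)(C)C)CC1
F2 | step 4 | lithium enolate | [Li]OC1=C[C@@](C)(C(=C)[Si](C)(C)C)CC1
F3 | step 4 | chlorozinc enolate | Cl[Zn]OC1=C[C@@](C)(C(=C)[Si](C)(C)C)CC1
F4 | step 10 | 9β-alcohol (C9 epimer of 15) | CC(C)[C@]1(O)CC[C@]2(C)C[C@@H](O)C(=C)C[C@H](OCc3ccccc3)[C@H]21
F5 | step 10 | α-methylene ketone (C9 ketone) | CC(C)[C@]1(O)CC[C@]2(C)CC(=O)C(=C)C[C@H](OCc3ccccc3)[C@H]21
F6 | step 12 | 8β-hydroxy-8α-hydroxymethyl diol | CC(C)[C@]1(O)CC[C@]2(C)C[C@H](O[Si](C)(C)C(C)(C)C)[C@@](CO)(O)C[C@H](OCc3ccccc3)[C@H]21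
F7 | step 12 | primary monotosylate of F6 | CC(C)[C@]1(O)CC[C@]2(C)C[C@H](O[Si](C)(C)C(C)(C)C)[C@@](COS(=O)(=O)c3ccc(C)cc3)(O)C[C@H](OCc4ccccc4)[C@H]21
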